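**Retrosynthetic overview**

1. Rings A and B are bought as arenes; only ring C is built, last, through one C–C bond (C2–C3) and one C–O bond (O1–C2).
2. Ring A piece: 2'-hydroxy-6'-methoxyacetophenone 1 is para-hydroxylated (Elbs, via aryl sulfate 2) to hydroquinone 3, then mono-methylated to acetophenone 4.
3. Ring B piece: 1,2,4-trimethoxybenzene 5 is lithiated between two OMe groups (aryllithium 6), then formylated (adduct 7) to 2,3,6-trimethoxybenzaldehyde 8.
4. C2–C3 disconnection: Claisen–Schmidt condensation of 4 with 8 (aldol 9) gives 2'-hydroxychalcone 10.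
5. O1–C2 disconnection: oxidative cyclization of 10 (flavanone 11) closes ring C and gives flavone 12.

Assumption: the target has no stereocentre and rotates freely about the C2–C1' bond, so it is achiral and no enantiocontrol is needed.

**Step 1**
Reactants: 1 2'-hydroxy-6'-methoxyacetophenone [1-(2-hydroxy-6-methoxyphenyl)ethanone]
Product: 3 1-(3,6-dihydroxy-2-methoxyphenyl)ethanone, via aryl sulfate 2 (not isolated)
Conditions: K2S2O8, aq KOH, 15–20 °C, 24 h; then conc. HCl, 90 °C
Reagents that add atoms: potassium peroxodisulfate, [K+].[K+].[O-]S(=O)(=O)OOS(=O)(=O)[O-]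
Why: Elbs persulfate oxidation, in which the phenoxide of 1 attacks the peroxide oxygen through its free para carbon to give aryl sulfate 2, which acid hydrolysis unmasks as the hydroquinone; no stereocentre is formed.

**Step 2**
Reactants: 3 1-(3,6-dihydroxy-2-methoxyphenyl)ethanone
Product: 4 1-(6-hydroxy-2,3-dimethoxyphenyl)ethanone
Conditions: Me2SO4 (1.05 equiv), K2CO3 (1.1 equiv), acetone, reflux
Reagents that add atoms: dimethyl sulfate, COS(=O)(=O)OC
Why: Williamson-type O-methylation, selective because the 6-OH is hydrogen-bonded to the acetyl C=O and far less nucleophilic than the free 3-OH; no stereocentre is formed.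

**Step 3**
Reactants: 5 1,2,4-trimethoxybenzene
Product: 8 2,3,6-trimethoxybenzaldehyde, via 2,3,6-trimethoxyphenyllithium 6 (not isolated), via lithium hemiaminal alkoxide 7 (not isolated)
Conditions: n-BuLi, TMEDA, THF, 0 °C; DMF, 0 °C to rt; aq HCl
Reagents that add atoms: N,N-dimethylformamide, CN(C)C=O
Why: Directed ortho-metalation at C3 of 5, the only position flanked by two OMe groups, then Bouveault formylation of 6 with DMF, whose tetrahedral adduct 7 (racemic) collapses to the achiral aldehyde on acidic work-up.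

**Step 4**
Reactants: 4 1-(6-hydroxy-2,3-dimethoxyphenyl)ethanone; 8 2,3,6-trimethoxybenzaldehyde
Product: 10 (E)-1-(6-hydroxy-2,3-dimethoxyphenyl)-3-(2,3,6-trimethoxyphenyl)prop-2-en-1-one, via aldol adduct 9 (not isolated)
Conditions: KOH, EtOH/H2O, rt, 48 h; then aq HCl
Reagents that add atoms: none
Why: Claisen–Schmidt crossed aldol condensation, in which the enolate of 4 adds to the non-enolisable aldehyde 8 and racemic aldol 9 loses water by E1cB to give the thermodynamically favoured E-enone, erasing the carbinol stereocentre.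

**Step 5**
Reactants: 10 (E)-1-(6-hydroxy-2,3-dimethoxyphenyl)-3-(2,3,6-trimethoxyphenyl)prop-2-en-1-one
Product: 12 5,6,2',3',6'-pentamethoxyflavone, via flavanone 11 (not isolated)
Conditions: I2 (10 mol %), DMSO, 130 °C, 2–4 h; aq Na2S2O3 work-up
Reagents that add atoms: none
Why: Iodine-catalysed oxidative cyclization in DMSO, in which 6-endo oxa-Michael addition of the phenol gives racemic flavanone 11 and α-iodination followed by HI loss dehydrogenates it to the γ-pyrone while DMSO reoxidises HI to I2, so no stereocentre remains.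

**Compound list**

1 | 2'-hydroxy-6'-methoxyacetophenone [1-(2-hydroxy-6-methoxyphenyl)ethanone] | CC(=O)c1c(O)cccc1OC | starting material
2 | aryl sulfate: potassium 3-acetyl-4-hydroxy-2-methoxyphenyl sulfate (not isolated) | CC(=O)c1c(O)ccc(OS(=O)(=O)[O-])c1OC.[K+] | intermediate
3 | 1-(3,6-dihydroxy-2-methoxyphenyl)ethanone (2',5'-dihydroxy-6'-methoxyacetophenone) | CC(=O)c1c(O)ccc(O)c1OC | intermediate
4 | 1-(6-hydroxy-2,3-dimethoxyphenyl)ethanone (6'-hydroxy-2',3'-dimethoxyacetophenone) | CC(=O)c1c(O)ccc(OC)c1OC | intermediate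
5 | 1,2,4-trimethoxybenzene | COc1ccc(OC)c(OC)c1 | starting material
6 | 2,3,6-trimethoxyphenyllithium (not isolated) | [Li]c1c(OC)ccc(OC)c1OC | intermediate
7 | lithium hemiaminal alkoxide: lithium (dimethylamino)(2,3,6-trimethoxyphenyl)methanolate, racemic (not isolated) | CN(C)C([O-])c1c(OC)ccc(OC)c1OC.[Li+] | intermediate
8 | 2,3,6-trimethoxybenzaldehyde | O=Cc1c(OC)ccc(OC)c1OC | intermediate
9 | aldol adduct: 3-hydroxy-1-(6-hydroxy-2,3-dimethoxyphenyl)-3-(2,3,6-trimethoxyphenyl)propan-1-one, racemic (not isolated) | COc1ccc(OC)c(C(O)CC(=O)c2c(O)ccc(OC)c2OC)c1OC | intermediate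
10 | (E)-1-(6-hydroxy-2,3-dimethoxyphenyl)-3-(2,3,6-trimethoxyphenyl)prop-2-en-1-one (2'-hydroxychalcone) | COc1ccc(OC)c(/C=C/C(=O)c2c(O)ccc(OC)c2OC)c1OC | intermediate
11 | flavanone: 5,6-dimethoxy-2-(2,3,6-trimethoxyphenyl)chroman-4-one, racemic (not isolated) | COc1ccc(OC)c(C2CC(=O)c3c(OC)c(OC)ccc3O2)c1OC | intermediate
12 | 5,6,2',3',6'-pentamethoxyflavone | COc1ccc(OC)c(-c2cc(=O)c3c(OC)c(OC)ccc3o2)c1OC | target

**Totals**

Total step count: 5. Longest linear sequence: 4 steps (steps 1, 2, 4, 5 from compound 1); step 3 is the one-step branch that supplies ring B.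

**Three steps most likely to fail**

Step 1 (Elbs oxidation). This reaction typically gives only 25–40 % with much recovered 1 and dark over-oxidation products. The fallback takes the ring A oxygenation pattern from the arene instead of hydroxylating a phenol. It sets out from compound 5 and comes back to the route at compound 3. Compound 5 is lithiated to 6 as in step 3 and quenched with N-methoxy-N-methylacetamide (THF, −78 °C to rt) to give 2',3',6'-trimethoxyacetophenone F1. Oxidative demethylation of its para-dimethoxy pair with (NH4)2Ce(NO3)6 (tetravalent cerium) in MeCN/H2O at 0 °C gives 2-acetyl-3-methoxy-1,4-benzoquinone F2. This is reduced at once with aqueous Na2S2O4 in EtOAc to hydroquinone 3, which then takes step 2 as written.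

Step 4 (Claisen–Schmidt condensation). Both partners are di-ortho-substituted, and the ketone reacts as a poorly nucleophilic phenoxide-enolate dianion, so conversion may be slow and the aldehyde may be lost to Cannizzaro reaction. Partial closure of 10 to flavanone 11 is harmless, since step 5 accepts both. The fallback is a protecting-group route that sets out from compound 4 and comes back at compound 10. Compound 4 is converted with NaH and chloromethyl methyl ether (DMF, 0 °C) into 1-[2,3-dimethoxy-6-(methoxymethoxy)phenyl]ethanone F3. Its simple mono-enolate is condensed with 8 (KOH, EtOH, rt) to give (E)-1-[2,3-dimethoxy-6-(methoxymethoxy)phenyl]-3-(2,3,6-trimethoxyphenyl)prop-2-en-1-one F4. Acetal cleavage (3 M HCl, MeOH, 50 °C) then returns chalcone 10.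

Step 5 (I2/DMSO oxidative cyclization). The risks are nuclear iodination of the two electron-rich rings, HI-mediated loss of the 5-O-methyl group at 130 °C, and slow closure next to the di-ortho-substituted ring B. The fallback builds ring C at the β-diketone oxidation level, so no oxidation is needed. It sets out from compounds 4 and 5 and comes back at compound 12. Compound 5 is lithiated to 6 as in step 3 and trapped with CO2 (THF, −78 °C, then aq HCl) to give 2,3,6-trimethoxybenzoic acid F5. Treatment with (COCl)2 and catalytic DMF in CH2Cl2 gives 2,3,6-trimethoxybenzoyl chloride F6. The dilithium dianion of 4 (LiN(SiMe3)2, 3–4 equiv, THF, −78 to −10 °C) is C-acylated by F6 to give 1-(6-hydroxy-2,3-dimethoxyphenyl)-3-(2,3,6-trimethoxyphenyl)propane-1,3-dione F7. Cyclodehydration with H2SO4 (0.5 %) in AcOH at 100 °C gives 12.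

**Further compounds**

F1 | step 1 | 2',3',6'-trimethoxyacetophenone | CC(=O)c1c(OC)ccc(OC)c1OC
F2 | step 1 | 2-acetyl-3-methoxy-1,4-benzoquinone | CC(=O)C1=C(OC)C(=O)C=CC1=O
F3 | step 4 | 1-[2,3-dimethoxy-6-(methoxymethoxy)phenyl]ethanone | CC(=O)c1c(OCOC)ccc(OC)c1OC
F4 | step 4 | (E)-1-[2,3-dimethoxy-6-(methoxymethoxy)phenyl]-3-(2,3,6-trimethoxyphenyl)prop-2-en-1-one | COCOc1ccc(OC)c(OC)c1C(=O)/C=C/c1c(OC)ccc(OC)c1OC
F5 | step 5 | 2,3,6-trimethoxybenzoic acid | OC(=O)c1c(OC)ccc(OC)c1OC
F6 | step 5 | 2,3,6-trimethoxybenzoyl chloride | ClC(=O)c1c(OC)ccc(OC)c1OC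
F7 | step 5 | 1-(6-hydroxy-2,3-dimethoxyphenyl)-3-(2,3,6-trimethoxyphenyl)propane-1,3-dione | COc1ccc(OC)c(C(=O)CC(=O)c2c(O)ccc(OC)c2OC)c1OC
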